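## Structural features

The target is a depside without stereocentres. Ring A is a 2-hydroxy-4-methoxy-6-propylbenzoyl unit, ring B is a 2-methoxy-6-pentylbenzoic acid, and an aryl ester joins the ring A C1 carbonyl to the ring B C4 oxygen. Both carbonyl carbons lie between two ortho substituents (OH and propyl on ring A, OMe and pentyl on ring B). Acylation with the ring A acid is therefore hindered, and the ring B acid cannot be released from an ordinary ester by hydrolysis. The central aryl ester is the fragile point, since it is an activated ester with a phenoxide leaving group; the free ring B acid is electron-rich and should not be heated. The real difficulty is twofold: acylating the ring B phenol with the doubly ortho-substituted ring A acid while its own C2 hydroxyl stays free, and telling four phenolic oxygens apart (ring A C2 free, ring A C4 methylated, ring B C2 methylated, ring B C4 acylated). Ring A has the resorcylate pattern (carbonyl on C1, oxygens on C2 and C4, alkyl on C6), which is the fold of 3,5,7-trioxodecanoic acid, a butanoyl starter extended by three acetate units. The key step uses this: a 1,3-dioxin-4-one masks the C1 carbonyl together with the C2 oxygen, its C5 carbon becomes ring A C1 and adds to the propyl ketone carbon that becomes ring A C6, and aromatization leaves only the C4 oxygen free. The resulting acetonide serves both as protection of the C2 hydroxyl and as the activated acyl donor for the depside bond.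

## Logic of the disconnections

18 to 17: the O–CH2Ph bond of a benzyl ester on the ring B carboxyl is cut. Hydrogenolysis is neutral, whereas any hydrolytic unmasking would break the depside ester first. The demand is that 17 holds no other reducible or benzylic group.

17 to 10 and 15: the ring A acyl C–O(aryl) bond is cut, which divides the molecule into two arenes of similar size. The acyl partner is 10 and not a free acid, because the acetonide activates the hindered carbonyl and releases the ring A C2 hydroxyl, with loss of acetone, in the coupling itself. The forward step requires the phenoxide 16 to add to a carbonyl flanked by the propyl group, and the product phenoxide must not compete for 10.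

10 to 9: the O–CH3 bond at C7 is cut. The hydroxyl of 9 is the only free one, so no selectivity is needed; the base must only be too weak a nucleophile to open the acetonide.

9 to 7: the C4a–C5 bond of 9 (ring A C1–C6) is cut and water is added back. This opens the carbocycle to a linear chain in which all ring A carbons and oxygens are already present. The forward step must cyclize through carbon in the one productive fold and must not disturb the dioxinone.

7 to 3 and 5: the bond between the side-chain C3 methylene and the C4 carbonyl of 7 is cut, a Claisen retron. This gives a four-carbon acyl donor and a keto-dioxinone. The forward step must acylate the terminal carbon of dianion 6, not its central carbon or an oxygen.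

5 to 4: the N–acyl bond is cut. The acyl imidazole is preferred over 4 itself because its moderated reactivity should limit double acylation and O-acylation by a dianion.

3 to 1: the bond between the side-chain methylene and the acetyl carbonyl is cut. The forward step is γ-acylation of dienolate 2; it needs γ- over α-selectivity and must allow for 3 being more acidic than 1.

15 to 14: the O–Si bond at ring B C4 is cut. Fluoride must remove the silyl group without touching the hindered benzyl ester.

14 to 13: the O–CH3 bond at ring B C2 is cut. The forward methylation acts on a hydrogen-bonded phenol and must not displace the silyl group from the C4 oxygen.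

13 to 12: the O–Si bond is cut. The temporary silyl group is needed because the C4 hydroxyl of 12 is the more acidic and nucleophilic one, so direct methylation would go to the wrong oxygen; the forward silylation must select C4 over C2.

12 to 11: the ester O–CH2Ph bond is cut. This leads to a purchasable acid that holds the whole carbon skeleton of ring B; the forward esterification must proceed through the carboxylate without activating or heating the acid.

## Other disconnections considered

Alternative 1: The cut removes two substituents from ring B at once, the C6–pentyl and C1–carboxyl bonds, and leads back to A1, 1-fluoro-3-methoxy-5-[(triisopropylsilyl)oxy]benzene.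
- Forward step: A2 (pentyllithium) would deprotonate A1 between fluorine and methoxy, fluoride would leave to give an aryne, and a second equivalent of A2 would add meta to the methoxy group so that the new aryllithium sits ortho to it. Carboxylation would give A3, 2-methoxy-6-pentyl-4-[(triisopropylsilyl)oxy]benzoic acid, and benzylation of its carboxylate would give 14.
- In its favour: the two ring B oxygens are differentiated before any carbon is attached, so the selective silylation and the methylation of a chelated phenol (steps 7 and 8) are not needed. The arene is also cheaper than 11.
- Against it: A1 has three ring positions between two heteroatoms, and deprotonation must choose the one between F and OMe. Lithiation next to the silyloxy group would open the wrong aryne or start silyl migration, and the aryllithium can add to a second aryne. A2 is pyrophoric and is needed in at least two equivalents at staged temperatures.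
- Comparison: in step count it is the equal of the chosen plan for this part (silylation of the parent phenol of A1, the aryne step and benzylation, against steps 6 to 8). On raw-material cost and on oxygen differentiation it is the better plan. Mechanistically it depends on kinetic regiocontrol in two consecutive organolithium events, whereas the chosen plan uses three ordinary O-functionalizations on a purchased skeleton. It does nothing for ring A or the depside bond.

Alternative 2: Ring A is cut at C1–C2 and C5–C6, and the depside ester is already present in the precursor A4, benzyl 4-(hex-2-ynoyloxy)-2-methoxy-6-pentylbenzoate, the ynoate of 15.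
- Forward step: A5 (Brassard's diene, 1,3-dimethoxy-1-(trimethylsilyloxy)buta-1,3-diene) would add across the triple bond of A4, its methylene terminus at the propyl-bearing carbon and its ketene acetal carbon at the ester-bearing carbon. Loss of one alkoxy group and desilylation would aromatize the adduct to A6, which is the same compound as 17.
- In its favour: the hindered aryl ester is made while the acid is still an unhindered ynoic acid. The ring A oxygens arrive differentiated (C2 from the silyl ketene acetal, C4 from the enol ether). The way to 17 would be about four steps shorter, or three if A5 has to be prepared.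
- Against it: a 3-alkylpropiolate is a sluggish dienophile and would need temperatures at which the ketene acetal decomposes. The aryl ester of A4 is an acyl donor towards the nucleophilic diene, so C-acylation or a stalled Michael adduct may compete. Aromatization must expel the methoxy and not the silyloxy group, or the C2 oxygen ends methylated. Acylation of 15 with an ynoic acid under carbodiimide and amine catalysis risks isomerization to the allenoate.
- Comparison: on step economy and on the depside-bond problem this alternative is the better plan. Regiocontrol is equal, being set by polarity in both. Its key step is a forcing cycloaddition late on a substrate that carries all of ring B, against a room-temperature aldol on a small fragment. The chosen plan is preferred for the reliability of each step, not for brevity.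

Alternative 3: Ring B is assembled from acyclic parts by cutting C1–C2, C2–C3 and C4–C5.
- Forward step: irradiation of A7, benzyl (2E)-3-(2-diazoacetyl)oct-2-enoate, would bring about a Wolff rearrangement. The ketene so formed would combine with A8, ethynyloxytri(propan-2-yl)silane, by [2+2] cycloaddition, four-electron ring opening, six-electron ring closure and tautomerization. The product A9, benzyl 2-hydroxy-6-pentyl-4-[(triisopropylsilyl)oxy]benzoate, is identical with 13.
- In its favour: the regiochemistry is fixed by the connectivity of the partners. The C2 hydroxyl comes free and the C4 oxygen silylated, with no selection between two hydroxyls. The supply of 11 is not needed, and any alkyl chain could be introduced.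
- Against it: A7 needs several steps, including a diazo transfer or a diazomethane acylation and a defined trisubstituted alkene. A8 is a sensitive reagent that is not trivial to make. The sequence needs a photochemical and a thermal stage. All this would deliver a compound that two simple steps give from 11.
- Comparison: the structural outcome is equal, since it is the same compound. On regiocontrol it is the equal and arguably the better. On step economy and operational safety it is clearly worse for this target. Mechanistically it sets four consecutive pericyclic events against two protecting-group operations.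

Key step: step 4

Remark on the chemistry: the target has no stereocentre, and the quoted precursor and product structures map onto ring A without correction. The one point tightened is that 7 is the masked form of 3,5,7-trioxodecanoic acid (butanoyl starter plus three acetate units). Compound 7 is drawn as the triketo form although it should exist largely as enol tautomers; it is used crude and without protecting groups, and 11 is assumed to be purchasable.

## Route

Step 1
Reactants: 1 2,2,6-trimethyl-4H-1,3-dioxin-4-one
Product: 3 2,2-dimethyl-6-(2-oxopropyl)-4H-1,3-dioxin-4-one, via lithium dienolate 2 (not isolated)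
Conditions: LiN(SiMe3)2 (1.0 equiv), THF, −78 °C, 1 h; AcCl (0.5 equiv), −78 °C, 1 h; aq NH4Cl
Reagents that add atoms: acetyl chloride, CC(=O)Cl
Why: LiN(SiMe3)2 removes a proton from the C6 methyl group to give the dienolate 2, which should be acylated at its γ-carbon (vinylogous Claisen acylation); half an equivalent of acetyl chloride is used because 3 is more acidic than 1 and consumes a second equivalent of 2 as it forms.

Step 2
Reactants: 4 butanoyl chloride
Product: 5 1-(1H-imidazol-1-yl)butan-1-one
Conditions: imidazole (2.0 equiv), CH2Cl2, 0 °C to rt; filter, concentrate, use at once
Reagents that add atoms: imidazole, c1c[nH]cn1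
Why: Nucleophilic acyl substitution at the acid chloride; the second equivalent of imidazole binds HCl and is filtered off as its salt, leaving an acyl donor of moderated reactivity.

Step 3
Reactants: 3 2,2-dimethyl-6-(2-oxopropyl)-4H-1,3-dioxin-4-one; 5 1-(1H-imidazol-1-yl)butan-1-one
Product: 7 6-(2,4-dioxoheptyl)-2,2-dimethyl-4H-1,3-dioxin-4-one, via dilithium dienediolate 6 (not isolated)
Conditions: LiN(iPr)2 (2.2 equiv), THF, −78 °C, 1 h; 5 (1.0 equiv), −78 to −40 °C; 1 M HCl to pH 3, cold work-up, crude 7 used directly
Reagents that add atoms: none
Why: Two equivalents of LiN(iPr)2 give the dienediolate 6, whose terminal and least stabilized carbanion is the most nucleophilic site (dianion Claisen condensation); the product forms as its diketonate, which should block a second acylation, and is released on acidification.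

Step 4
Reactants: 7 6-(2,4-dioxoheptyl)-2,2-dimethyl-4H-1,3-dioxin-4-one
Product: 9 7-hydroxy-2,2-dimethyl-5-propyl-4H-benzo[d][1,3]dioxin-4-one, via cyclic aldol adduct 8 (not isolated)
Conditions: Et3N (3 equiv), CH2Cl2, rt, 12–16 h; aq citric acid
Reagents that add atoms: none
Why: Et3N reversibly deprotonates the side chain; removal of a proton from the methylene between the dioxinone C6 and the first ketone gives a dienolate that is nucleophilic at the dioxinone C5. C5 adds to the propyl ketone carbonyl in an intramolecular aldol reaction, a 6-(enolexo)-exo-trig closure that forms the ring A C1–C6 bond and the tertiary alcohol 8. Base-induced loss of water from 8 and enolization of the remaining ring ketone give the phenol, and the gain of aromaticity makes the sequence irreversible. The closest known reaction type is the amine-mediated cycloaromatization of diketo-dioxinones to isopropylidene-protected resorcylates, a biomimetic polyketide aldol condensation. No stereocentre remains, because the carbinol carbon of 8 becomes an aromatic carbon. The step needs regioselective C-cyclization in a single fold, and the substrate secures it: the dioxinone carbonyl is locked trans to the side chain across the ring C5=C6 bond, so a Claisen closure onto it cannot form a six-membered ring, and any other carbon–carbon closure would give a four-membered ring. O-Cyclization to a pyranone and thermal loss of acetone from the dioxinone are the remaining competitors, and both should be suppressed by the weak base at room temperature.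

Step 5
Reactants: 9 7-hydroxy-2,2-dimethyl-5-propyl-4H-benzo[d][1,3]dioxin-4-one
Product: 10 7-methoxy-2,2-dimethyl-5-propyl-4H-benzo[d][1,3]dioxin-4-one
Conditions: MeI (1.5 equiv), K2CO3 (1.5 equiv), acetone, rt
Reagents that add atoms: iodomethane, CI
Why: Williamson methylation of the only free phenol of 9, which is acidic because it is para to the carbonyl; K2CO3 suspended in acetone offers no nucleophile able to open the acetonide.

Step 6
Reactants: 11 olivetolic acid (2,4-dihydroxy-6-pentylbenzoic acid)
Product: 12 benzyl 2,4-dihydroxy-6-pentylbenzoate
Conditions: BnBr (1.05 equiv), KHCO3 (1.2 equiv), DMF, rt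
Reagents that add atoms: benzyl bromide, BrCc1ccccc1
Why: KHCO3 deprotonates only the carboxylic acid and the carboxylate is alkylated by benzyl bromide (SN2 esterification), which avoids activating or heating the decarboxylation-prone acid; the phenols stay protonated.

Step 7
Reactants: 12 benzyl 2,4-dihydroxy-6-pentylbenzoate
Product: 13 benzyl 2-hydroxy-6-pentyl-4-[(triisopropylsilyl)oxy]benzoate
Conditions: iPr3SiCl (1.1 equiv), imidazole (2.2 equiv), DMF, 0 °C to rt
Reagents that add atoms: chlorotriisopropylsilane, CC(C)[Si](Cl)(C(C)C)C(C)C
Why: Silylation with a bulky silyl chloride and imidazole should take the free and more acidic C4 hydroxyl; the C2 hydroxyl is hydrogen-bonded to the ester carbonyl and crowded by it, so it should stay untouched.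

Step 8
Reactants: 13 benzyl 2-hydroxy-6-pentyl-4-[(triisopropylsilyl)oxy]benzoate
Product: 14 benzyl 2-methoxy-6-pentyl-4-[(triisopropylsilyl)oxy]benzoate
Conditions: MeI (3 equiv), K2CO3 (2 equiv), dry acetone, 50 °C, sealed vessel
Reagents that add atoms: iodomethane, CI
Why: Williamson methylation of the chelated C2 phenol needs warming and excess MeI; suspended K2CO3 in dry acetone should not be nucleophilic enough to attack the triisopropylsilyl ether, and the hindered benzyl ester is inert.

Step 9
Reactants: 14 benzyl 2-methoxy-6-pentyl-4-[(triisopropylsilyl)oxy]benzoate
Product: 15 benzyl 4-hydroxy-2-methoxy-6-pentylbenzoate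
Conditions: Bu4NF (1.1 equiv), AcOH (1.2 equiv), THF, 0 °C
Reagents that add atoms: none
Why: Fluoride cleaves aryl silyl ethers rapidly through Si–F bond formation; acetic acid buffers the phenoxide so that neither the benzyl ester nor the methyl ether is at risk.

Step 10
Reactants: 15 benzyl 4-hydroxy-2-methoxy-6-pentylbenzoate; 10 7-methoxy-2,2-dimethyl-5-propyl-4H-benzo[d][1,3]dioxin-4-one
Product: 17 benzyl 4-[(2-hydroxy-4-methoxy-6-propylbenzoyl)oxy]-2-methoxy-6-pentylbenzoate, via cesium phenoxide 16 (not isolated)
Conditions: 15 (1.1 equiv), Cs2CO3 (1.1 equiv), 4 Å sieves, DMF, rt, 15 min; 10 (1.0 equiv), rt to 50 °C; 1 M HCl, 0 °C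
Reagents that add atoms: none
Why: Addition–elimination transesterification: phenoxide 16 adds to the acylal-type carbonyl of 10, the dioxinone ring opens and the hemiketal alkoxide expels acetone, which should make the exchange irreversible and deliver the ring A C2 hydroxyl free. The cyclic acetonide holds the carbonyl in the ring plane and exposes it far better than an open 2,6-disubstituted ester, while the product phenoxide is chelated and hindered.

Step 11
Reactants: 17 benzyl 4-[(2-hydroxy-4-methoxy-6-propylbenzoyl)oxy]-2-methoxy-6-pentylbenzoate
Product: 18 4-[(2-hydroxy-4-methoxy-6-propylbenzoyl)oxy]-2-methoxy-6-pentylbenzoic acid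
Conditions: H2 (1 atm), 10% Pd/C, EtOAc, rt
Reagents that add atoms: none
Why: Hydrogenolysis of the benzylic C–O bond over palladium on carbon is neutral; aryl esters, aryl methyl ethers and the free phenol are inert, so the acid should be unveiled without touching the depside bond.

## Compound list

1 | 2,2,6-trimethyl-4H-1,3-dioxin-4-one | CC1=CC(=O)OC(C)(C)O1 | starting material
2 | lithium 2,2-dimethyl-6-methylidene-6H-1,3-dioxin-4-olate (lithium dienolate of 1) | [Li+].C=C1C=C([O-])OC(C)(C)O1 | intermediate
3 | 2,2-dimethyl-6-(2-oxopropyl)-4H-1,3-dioxin-4-one | CC(=O)CC1=CC(=O)OC(C)(C)O1 | intermediate
4 | butanoyl chloride | CCCC(=O)Cl | starting material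
5 | 1-(1H-imidazol-1-yl)butan-1-one | CCCC(=O)n1ccnc1 | intermediate
6 | dilithium 2,2-dimethyl-6-(2-oxidoprop-2-en-1-ylidene)-6H-1,3-dioxin-4-olate (dianion of 3) | [Li+].[Li+].C=C([O-])C=C1C=C([O-])OC(C)(C)O1 | intermediate
7 | 6-(2,4-dioxoheptyl)-2,2-dimethyl-4H-1,3-dioxin-4-one | CCCC(=O)CC(=O)CC1=CC(=O)OC(C)(C)O1 | intermediate
8 | 5-hydroxy-2,2-dimethyl-5-propyl-5,6-dihydro-4H-1,3-benzodioxine-4,7(8H)-dione (racemic, transient) | CCCC1(O)CC(=O)CC2=C1C(=O)OC(C)(C)O2 | intermediate
9 | 7-hydroxy-2,2-dimethyl-5-propyl-4H-benzo[d][1,3]dioxin-4-one | CCCc1cc(O)cc2OC(C)(C)OC(=O)c12 | intermediate
10 | 7-methoxy-2,2-dimethyl-5-propyl-4H-benzo[d][1,3]dioxin-4-one | CCCc1cc(OC)cc2OC(C)(C)OC(=O)c12 | intermediate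
11 | olivetolic acid (2,4-dihydroxy-6-pentylbenzoic acid) | CCCCCc1cc(O)cc(O)c1C(=O)O | starting material
12 | benzyl 2,4-dihydroxy-6-pentylbenzoate | CCCCCc1cc(O)cc(O)c1C(=O)OCc1ccccc1 | intermediate
13 | benzyl 2-hydroxy-6-pentyl-4-[(triisopropylsilyl)oxy]benzoate | CCCCCc1cc(O[Si](C(C)C)(C(C)C)C(C)C)cc(O)c1C(=O)OCc1ccccc1 | intermediate
14 | benzyl 2-methoxy-6-pentyl-4-[(triisopropylsilyl)oxy]benzoate | CCCCCc1cc(O[Si](C(C)C)(C(C)C)C(C)C)cc(OC)c1C(=O)OCc1ccccc1 | intermediate
15 | benzyl 4-hydroxy-2-methoxy-6-pentylbenzoate | CCCCCc1cc(O)cc(OC)c1C(=O)OCc1ccccc1 | intermediate
16 | cesium 4-(benzyloxycarbonyl)-3-methoxy-5-pentylphenolate | [Cs+].CCCCCc1cc([O-])cc(OC)c1C(=O)OCc1ccccc1 | intermediate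
17 | benzyl 4-[(2-hydroxy-4-methoxy-6-propylbenzoyl)oxy]-2-methoxy-6-pentylbenzoate | CCCCCc1cc(OC(=O)c2c(O)cc(OC)cc2CCC)cc(OC)c1C(=O)OCc1ccccc1 | intermediate
18 | 4-[(2-hydroxy-4-methoxy-6-propylbenzoyl)oxy]-2-methoxy-6-pentylbenzoic acid | CCCCCc1cc(OC(=O)c2c(O)cc(OC)cc2CCC)cc(OC)c1C(=O)O | target

## Step count and least certain steps

Total step count: 11. Longest linear sequence: 6 steps (steps 1, 3, 4, 5, 10, 11 from 1; equally steps 6 to 11 from 11).

Step 4 (key step).
- What may go wrong: cyclization through an enol oxygen to a pyranone in place of the C-aldol, a stalled dehydration of the aldol adduct, or loss of acetone from the dioxinone on any warming, which diverts material to ketene-derived products. The substrate is used crude, so residues from step 3 may steer it as well.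
- Fallback: go through the open chain on purpose. Setting out from 7, heating in toluene with tert-butanol should release the acylketene and trap it as tert-butyl 3,5,7-trioxodecanoate F1. Cs2CO3 in methanol followed by mild acidification should aromatize it by the same aldol fold to tert-butyl 2,4-dihydroxy-6-propylbenzoate F2. Trifluoroacetic acid, trifluoroacetic anhydride and acetone should then cleave the tert-butyl ester and close the acetonide, which returns to the route at 9.

Step 10.
- What may go wrong: slow addition at the hindered carbonyl with reversal of the tetrahedral intermediate (the incoming phenoxide is the better leaving group until acetone is lost), hydrolysis of the acetonide by traces of water, and further acylation of the product phenoxide by a second molecule of the acyl donor.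
- Fallback: activate the acid and not the acetonide. Setting out from 10, KOH in aqueous DMSO and acidification should give 2-hydroxy-4-methoxy-6-propylbenzoic acid F3. This acid with 15 and trifluoroacetic anhydride in toluene (esterification through the mixed anhydride, the classical depside coupling, which tolerates a chelated ortho hydroxyl and suits hindered acids) should give 17, where the route is rejoined.

Step 3.
- What may go wrong: proton transfer from the product to unreacted dianion with incomplete conversion, acylation at oxygen or a second acylation, and uncontrolled cyclization of the product during work-up or on silica.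
- Fallback: replace the acylation by aldol addition and oxidation. Setting out from 3, the dianion 6 should add to butanal at −78 °C to give 6-(4-hydroxy-2-oxoheptyl)-2,2-dimethyl-4H-1,3-dioxin-4-one F4 (racemic; its stereocentre disappears in the next operation). Dess–Martin periodinane in CH2Cl2 should oxidize it under non-basic conditions to 7.

Step 8.
- What may go wrong: loss or migration of the silyl group under the carbonate conditions followed by methylation of the C4 oxygen, or incomplete methylation of the chelated phenol.
- Fallback: use an allyl ether, which is inert to base. Setting out from 12, allyl bromide and K2CO3 in acetone should alkylate only the C4 hydroxyl to give benzyl 2-hydroxy-6-pentyl-4-(prop-2-en-1-yloxy)benzoate F5. MeI and K2CO3 in DMF should then give benzyl 2-methoxy-6-pentyl-4-(prop-2-en-1-yloxy)benzoate F6. Pd(PPh3)4 (zerovalent palladium) with morpholine in THF should remove the allyl group, returning to the route at 15.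

## Further compounds

F1 | step 4 | tert-butyl 3,5,7-trioxodecanoate | CCCC(=O)CC(=O)CC(=O)CC(=O)OC(C)(C)C
F2 | step 4 | tert-butyl 2,4-dihydroxy-6-propylbenzoate | CCCc1cc(O)cc(O)c1C(=O)OC(C)(C)C
F3 | step 10 | 2-hydroxy-4-methoxy-6-propylbenzoic acid | CCCc1cc(OC)cc(O)c1C(=O)O
F4 | step 3 | 6-(4-hydroxy-2-oxoheptyl)-2,2-dimethyl-4H-1,3-dioxin-4-one (racemic) | CCCC(O)CC(=O)CC1=CC(=O)OC(C)(C)O1
F5 | step 8 | benzyl 2-hydroxy-6-pentyl-4-(prop-2-en-1-yloxy)benzoate | C=CCOc1cc(O)c(C(=O)OCc2ccccc2)c(CCCCC)c1
F6 | step 8 | benzyl 2-methoxy-6-pentyl-4-(prop-2-en-1-yloxy)benzoate | C=CCOc1cc(OC)c(C(=O)OCc2ccccc2)c(CCCCC)c1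
A1 | alternative 1 | 1-fluoro-3-methoxy-5-[(triisopropylsilyl)oxy]benzene | COc1cc(F)cc(O[Si](C(C)C)(C(C)C)C(C)C)c1
A2 | alternative 1 | pentyllithium | [Li]CCCCC
A3 | alternative 1 | 2-methoxy-6-pentyl-4-[(triisopropylsilyl)oxy]benzoic acid | CCCCCc1cc(O[Si](C(C)C)(C(C)C)C(C)C)cc(OC)c1C(=O)O
A4 | alternative 2 | benzyl 4-(hex-2-ynoyloxy)-2-methoxy-6-pentylbenzoate | CCCC#CC(=O)Oc1cc(CCCCC)c(C(=O)OCc2ccccc2)c(OC)c1
A5 | alternative 2 | 1,3-dimethoxy-1-(trimethylsilyloxy)buta-1,3-diene | C=C(OC)C=C(OC)O[Si](C)(C)C
A6 | alternative 2 | benzyl 4-[(2-hydroxy-4-methoxy-6-propylbenzoyl)oxy]-2-methoxy-6-pentylbenzoate (identical with 17) | CCCCCc1cc(OC(=O)c2c(O)cc(OC)cc2CCC)cc(OC)c1C(=O)OCc1ccccc1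
A7 | alternative 3 | benzyl (2E)-3-(2-diazoacetyl)oct-2-enoate | CCCCC/C(=C\C(=O)OCc1ccccc1)C(=O)C=[N+]=[N-]
A8 | alternative 3 | ethynyloxytri(propan-2-yl)silane | C#CO[Si](C(C)C)(C(C)C)C(C)C
A9 | alternative 3 | benzyl 2-hydroxy-6-pentyl-4-[(triisopropylsilyl)oxy]benzoate (identical with 13) | CCCCCc1cc(O[Si](C(C)C)(C(C)C)C(C)C)cc(O)c1C(=O)OCc1ccccc1
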